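Everything rests on cutting ring A of the depsidone back to a 2-pyrone and an alkyne. Numbered as a benzoate, ring A carries methyl at C3, methoxy at C4, hydrogen at C5 and methyl at C6, exactly as C3 to C6 of 4-methoxy-3,6-dimethyl-2-pyrone; the ether carbon C2 and the carboxyl-bearing carbon C1 therefore come from a benzyl 3-aryloxypropiolate that already carries ring B on oxygen. One thermal cycloaddition with loss of carbon dioxide forms C3–C2 and C6–C1, closes ring A and delivers the hindered diaryl ether and the carboxyl together. Lactonisation, unmasking and an acylative dynamic kinetic resolution of the lactol follow.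

Key step: step 14

Atom labels: ring A is numbered as the benzoate formed in step 14 and is always written "ring-A C1" to "ring-A C6": C1 (carboxyl-bearing carbon), C2 (ether carbon), C3 (methyl carbon), C4 (methoxy carbon), C5 (CH), C6 (methyl carbon). Ring B has B1 (ether carbon), B2 (carbon of the ester oxygen), B3 (C–CH2OH), B4 (C–OH), B5 (carbon bearing the lactone C=O), B6 (carbon bearing the lactol carbon). In phthalide numbering, phthalide C3 is the lactol carbon, C4 = B1, C5 = B2, C6 = B3, C7 = B4. "ArB–O" denotes the ring-B phenol made in step 9, bound through its B1 oxygen.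

Assumption: the hemiacylal carbon (the only stereocentre) epimerises through the open formyl acid in basic or aqueous media but is taken to hold its configuration in neutral, water-free, cold solution; it is therefore fixed as an acylal in step 18 and released last.

Assumption: the sense of induction of the isothiourea in step 18 is assigned on the racemate, and the catalyst antipode that gives the (R)-acylal is used.

Remark: an acylative dynamic kinetic resolution ends in an ester, so the free lactol needs a separate neutral release (step 19). B3–CH2OH and B4–OH are masked together as one isopropylidene acetal, which saves a protecting step and keeps silicon out of the route. All acetal carbons written without configuration are racemic.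

Step 1
Reactants: 1 sesamol (1,3-benzodioxol-5-ol)
Product: 2 6-bromo-1,3-benzodioxol-5-ol
Conditions: NBS (1.0 equiv), MeCN, −20 → 0 °C
Reagents that add atoms: N-bromosuccinimide, O=C1CCC(=O)N1Br
Why: Electrophilic aromatic bromination; the position ortho to OH and para to a dioxole oxygen (the future B5) is the most activated and least hindered site of sesamol.

Step 2
Reactants: 2 6-bromo-1,3-benzodioxol-5-ol
Product: 3 5-bromo-6-(methoxymethoxy)-1,3-benzodioxole
Conditions: MOMCl, iPr2NEt, CH2Cl2, 0 → 20 °C
Reagents that add atoms: chloromethyl methyl ether, COCCl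
Why: Williamson-type O-alkylation gives a MOM ether that tolerates organolithiums and later acts as an ortho-directing group.

Step 3
Reactants: 3 5-bromo-6-(methoxymethoxy)-1,3-benzodioxole
Product: 5 N,N-diethyl-6-(methoxymethoxy)-1,3-benzodioxole-5-carboxamide, via aryllithium 4 (not isolated)
Conditions: n-BuLi, THF, −78 °C; then ClC(O)NEt2, −78 → 0 °C
Reagents that add atoms: N,N-diethylcarbamoyl chloride, CCN(CC)C(=O)Cl
Why: Bromine–lithium exchange is faster than ring deprotonation at −78 °C, and acylation of the aryllithium by the carbamoyl chloride places the future B5 carboxyl carbon regiospecifically as a tertiary amide.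

Step 4
Reactants: 5 N,N-diethyl-6-(methoxymethoxy)-1,3-benzodioxole-5-carboxamide
Product: 7 N,N-diethyl-4,7-diformyl-6-(methoxymethoxy)-1,3-benzodioxole-5-carboxamide, via 4,7-dilithio amide 6 (not isolated)
Conditions: s-BuLi (2.5 equiv), TMEDA, THF, −78 °C; then DMF, −78 → 0 °C; aq. NH4Cl
Reagents that add atoms: N,N-dimethylformamide, CN(C)C=O
Why: Double directed ortho-metalation; the only two ring hydrogens each lie between two directing groups (amide and dioxole oxygen at the future B6, MOM ether and dioxole oxygen at the future B3), so both are lithiated and formylated whatever the order of deprotonation.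

Step 5
Reactants: 7 N,N-diethyl-4,7-diformyl-6-(methoxymethoxy)-1,3-benzodioxole-5-carboxamide
Product: 8 rac-6-formyl-3,7-dihydroxy-4,5-(methylenedioxy)phthalide
Conditions: 3 M aq. HCl, 1,4-dioxane, 60 °C
Reagents that add atoms: water, O
Why: Acid hydrolysis with neighbouring-group participation; the amide oxygen adds to the protonated ortho-formyl group and diethylamine is expelled, giving the 3-hydroxyphthalide while the MOM ether is cleaved, and only the formyl group ortho to the amide can cyclise, which fixes B5 as the carbonyl carbon and B6 as the bearer of the (racemic) lactol carbon.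

Step 6
Reactants: 8 rac-6-formyl-3,7-dihydroxy-4,5-(methylenedioxy)phthalide
Product: 9 rac-6-formyl-4,5,7-trihydroxy-3-methoxyphthalide
Conditions: BCl3 (excess), CH2Cl2, −78 → 20 °C; then MeOH, 60 °C; aqueous work-up, argon
Reagents that add atoms: methanol, CO
Why: Lewis-acid ether cleavage opens the methylenedioxy ring (both oxygens sit ortho to a chelating formyl-type carbon) to the catechol, and the methanolic HCl of the quench converts the lactol into its methyl pseudo-ester (Fischer-type acetalisation), any dimethyl acetal of the aldehyde reverting on aqueous work-up.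

Step 7
Reactants: 9 rac-6-formyl-4,5,7-trihydroxy-3-methoxyphthalide
Product: 10 rac-5-(benzyloxy)-6-formyl-4,7-dihydroxy-3-methoxyphthalide
Conditions: BnBr (1.0 equiv), KHCO3, DMF, 20 °C, argon
Reagents that add atoms: benzyl bromide, BrCc1ccccc1
Why: Regioselective Williamson etherification; one equivalent of weak base ionises only the most acidic phenol, B2–OH (para to the lactone carbonyl and ortho to the formyl group), whereas B4–OH is locked between two carbonyl acceptors and B1–OH is conjugated to neither.

Step 8
Reactants: 10 rac-5-(benzyloxy)-6-formyl-4,7-dihydroxy-3-methoxyphthalide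
Product: 11 rac-5-(benzyloxy)-4,7-dihydroxy-6-(hydroxymethyl)-3-methoxyphthalide
Conditions: NaBH4, THF–MeOH, −10 °C; aq. NH4Cl
Reagents that add atoms: none
Why: Borohydride reduction of the aryl aldehyde is much faster than attack on the lactone or pseudo-ester at low temperature.

Step 9
Reactants: 11 rac-5-(benzyloxy)-4,7-dihydroxy-6-(hydroxymethyl)-3-methoxyphthalide
Product: 12 rac ring-B phenol (6-CH2O/7-O isopropylidene acetal of 11; 5-benzyloxy; free 4-OH at B1)
Conditions: Me2C(OMe)2, PPTS (cat.), acetone, 20 °C
Reagents that add atoms: 2,2-dimethoxypropane, COC(C)(C)OC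
Why: Acid-catalysed transketalisation closes the six-membered 1,3-dioxine across the salicyl alcohol unit (B3–CH2OH and B4–OH); B1–OH has no partner and stays free.

Step 10
Reactants: 13 3,3-dichloroacrylic acid
Product: 14 benzyl 3,3-dichloroprop-2-enoate
Conditions: BnBr, KHCO3, DMF, 20 °C
Reagents that add atoms: benzyl bromide, BrCc1ccccc1
Why: Carboxylate O-alkylation (SN2) under a weak base that does not attack the dichlorovinyl group.

Step 11
Reactants: 12 rac ring-B phenol; 14 benzyl 3,3-dichloroprop-2-enoate
Product: 15 benzyl 3-chloro-3-(ArB-oxy)prop-2-enoate (E/Z mixture)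
Conditions: Cs2CO3, DMF, 0 → 20 °C
Reagents that add atoms: none
Why: Vinylic nucleophilic substitution by addition–elimination; the phenoxide adds to the β-carbon of the acrylate and one chloride leaves, and the crowded product resists a second substitution.

Step 12
Reactants: 15 benzyl 3-chloro-3-(ArB-oxy)prop-2-enoate
Product: 16 benzyl 3-(ArB-oxy)prop-2-ynoate (aryl ynol ether ester; B2 benzyl ether, B3/B4 acetonide, B5/B6 as racemic 3-methoxyphthalide)
Conditions: LiN(SiMe3)2 (1.05 equiv), THF, −78 °C; pH 7 buffer
Reagents that add atoms: none
Why: Base-induced 1,2-dehydrochlorination of an α-chloro enol ether, a standard entry to alkynyl ethers; either alkene isomer can eliminate and the hindered amide base does not add to the ynoate at −78 °C.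

Step 13
Reactants: 17 4-hydroxy-3,6-dimethyl-2H-pyran-2-one
Product: 18 4-methoxy-3,6-dimethyl-2H-pyran-2-one
Conditions: Me2SO4, K2CO3, acetone, reflux
Reagents that add atoms: dimethyl sulfate, COS(=O)(=O)OC
Why: O-methylation of the vinylogous acid; under carbonate and dimethyl sulfate 4-hydroxy-2-pyrones give mainly the 4-methoxy-2-pyrone.

Step 14
Reactants: 16 benzyl 3-(ArB-oxy)prop-2-ynoate; 18 4-methoxy-3,6-dimethyl-2H-pyran-2-one
Product: 20 benzyl 2-(ArB-oxy)-4-methoxy-3,6-dimethylbenzoate (diaryl ether with complete ring A), via bicyclic lactone 19 (not isolated)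
Conditions: 18 (4 equiv), o-dichlorobenzene, BHT (cat.), 170 °C, sealed tube, argon
Reagents that add atoms: none
Why: Thermal normal-electron-demand [4+2] cycloaddition of the pyrone diene (C3=C4–C5=C6) across the alkyne gives the 2-oxabicyclo[2.2.2]octadienone 19, which loses carbon dioxide by retro-[4+2] and aromatises. The closest known reaction type is the Diels–Alder reaction of 2-pyrones with acetylenic esters, which gives benzoates after decarboxylation. Ring A is closed by an intermolecular two-bond cycloaddition (ring-A C3–C2 from pyrone C3 and the aryloxy carbon, ring-A C6–C1 from pyrone C6 and the ester-bearing carbon), so no separate cyclisation mode has to be enforced. No stereocentre is formed: the bridgehead centres of 19 vanish on aromatisation and the acetal carbon stays racemic. The one selectivity needed is regiochemical and is secured by matched polarisation: pyrone C3, made the nucleophilic terminus by the 4-methoxy group and the ring oxygen, bonds to the alkyne carbon β to the ester, which is the electrophilic terminus even though it carries the aryloxy group. The aryl ynol ether has no β-hydrogen for retro-ene ketene formation and should survive the temperature, while excess pyrone and strict exclusion of water favour the bimolecular path.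

Step 15
Reactants: 20 benzyl 2-(ArB-oxy)-4-methoxy-3,6-dimethylbenzoate
Product: 21 2-(ArB-oxy)-4-methoxy-3,6-dimethylbenzoic acid with free B2–OH (hydroxy acid)
Conditions: H2 (1 atm), 10% Pd/C, EtOAc, 20 °C
Reagents that add atoms: none
Why: Hydrogenolysis of the benzyl ester and the aryl benzyl ether over palladium; the acetonide, the methyl pseudo-ester and the lactone are inert under neutral conditions.

Step 16
Reactants: 21 hydroxy acid
Product: 22 protected depsidone (seven-membered lactone ring-A C1–C(=O)–O–B2; B3/B4 acetonide; racemic 3-methoxyphthalide)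
Conditions: EDC·HCl, DMAP (cat.), CH2Cl2 (high dilution), 0 → 20 °C
Reagents that add atoms: none
Why: Carbodiimide (Steglich-type) lactonisation; the activated ring-A acid is captured intramolecularly by B2–OH, closing the seven-membered depsidone ring.

Step 17
Reactants: 22 protected depsidone
Product: 23 racemic lactol triol (the target constitution with the hemiacylal carbon racemic)
Conditions: 1 M aq. H2SO4, 1,4-dioxane, 55 °C
Reagents that add atoms: water, O
Why: Acid-catalysed hydrolysis of the isopropylidene acetal and of the methyl pseudo-ester frees B3–CH2OH, B4–OH and the lactol; sulfuric acid is used so that no benzylic chloride can form.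

Step 18
Reactants: 23 racemic lactol triol
Product: 24 (R)-bis(propionate): propionate esters on the lactol oxygen, (R) at the acylal carbon, and on B3–CH2OH; B4–OH free
Conditions: (EtCO)2O (2.3 equiv), HyperBTM (10 mol %, antipode giving the (R)-acylal), iPr2NEt, CHCl3, 0 °C
Reagents that add atoms: propionic anhydride, CCC(=O)OC(=O)CC
Why: Acylative dynamic kinetic resolution of a 3-hydroxyphthalide; the amine base racemises the hemiacylal through its open formyl carboxylate while the chiral isothiourea transfers the acyl group to one enantiomer, which sets the stereocentre as a configurationally stable acylal, and the primary alcohol is esterified alongside while the chelated, doubly flanked B4–OH is expected to stay free.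

Step 19
Reactants: 24 (R)-bis(propionate)
Product: 25 CNP0321962.1, the (R)-lactol target
Conditions: immobilised Candida antarctica lipase B, n-BuOH, tert-butyl methyl ether, 0–5 °C; filter, evaporate cold, crystallise
Reagents that add atoms: none
Why: Lipase-catalysed transesterification to butan-1-ol removes the primary and the acylal propionate by acyl–oxygen cleavage under neutral, water-free, cold conditions, so no bond at the stereocentre is broken and the (R)-hemiacylal is released with retention.

Compound list
1 | sesamol (1,3-benzodioxol-5-ol) | Oc1ccc2OCOc2c1 | starting material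
2 | 6-bromo-1,3-benzodioxol-5-ol | Oc1cc2OCOc2cc1Br | intermediate
3 | 5-bromo-6-(methoxymethoxy)-1,3-benzodioxole | COCOc1cc2OCOc2cc1Br | intermediate
4 | [6-(methoxymethoxy)-1,3-benzodioxol-5-yl]lithium | [Li]c1cc2OCOc2cc1OCOC | intermediate (not isolated)
5 | N,N-diethyl-6-(methoxymethoxy)-1,3-benzodioxole-5-carboxamide | CCN(CC)C(=O)c1cc2OCOc2cc1OCOC | intermediate
6 | 4,7-dilithio derivative of amide 5 | CCN(CC)C(=O)c1c([Li])c2OCOc2c([Li])c1OCOC | intermediate (not isolated)
7 | N,N-diethyl-4,7-diformyl-6-(methoxymethoxy)-1,3-benzodioxole-5-carboxamide | CCN(CC)C(=O)c1c(C=O)c2OCOc2c(C=O)c1OCOC | intermediate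
8 | rac-6-formyl-3,7-dihydroxy-4,5-(methylenedioxy)phthalide | OC1OC(=O)c2c(O)c(C=O)c3OCOc3c12 | intermediate
9 | rac-6-formyl-4,5,7-trihydroxy-3-methoxyphthalide | COC1OC(=O)c2c(O)c(C=O)c(O)c(O)c12 | intermediate
10 | rac-5-(benzyloxy)-6-formyl-4,7-dihydroxy-3-methoxyphthalide | COC1OC(=O)c2c(O)c(C=O)c(OCc3ccccc3)c(O)c12 | intermediate
11 | rac-5-(benzyloxy)-4,7-dihydroxy-6-(hydroxymethyl)-3-methoxyphthalide | COC1OC(=O)c2c(O)c(CO)c(OCc3ccccc3)c(O)c12 | intermediate
12 | rac ring-B phenol: 6-CH2O/7-O isopropylidene acetal of 11, 5-benzyloxy, free 4-OH (B1) | COC1OC(=O)c2c3OC(C)(C)OCc3c(OCc3ccccc3)c(O)c12 | intermediate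
13 | 3,3-dichloroacrylic acid | OC(=O)C=C(Cl)Cl | starting material
14 | benzyl 3,3-dichloroprop-2-enoate | O=C(OCc1ccccc1)C=C(Cl)Cl | intermediate
15 | benzyl 3-chloro-3-(ArB-oxy)prop-2-enoate, E/Z mixture, racemic | O=C(OCc1ccccc1)C=C(Cl)Oc1c(OCc2ccccc2)c2COC(C)(C)Oc2c2C(=O)OC(OC)c12 | intermediate
16 | benzyl 3-(ArB-oxy)prop-2-ynoate, racemic | O=C(OCc1ccccc1)C#COc1c(OCc2ccccc2)c2COC(C)(C)Oc2c2C(=O)OC(OC)c12 | intermediate
17 | 4-hydroxy-3,6-dimethyl-2H-pyran-2-one | CC1=CC(O)=C(C)C(=O)O1 | starting material
18 | 4-methoxy-3,6-dimethyl-2H-pyran-2-one | COC1=C(C)C(=O)OC(C)=C1 | intermediate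
19 | benzyl 5-(ArB-oxy)-8-methoxy-1,4-dimethyl-3-oxo-2-oxabicyclo[2.2.2]octa-5,7-diene-6-carboxylate, diastereomer mixture | CC12C(=O)OC(C)(C=C1OC)C(C(=O)OCc1ccccc1)=C2Oc1c(OCc2ccccc2)c2COC(C)(C)Oc2c2C(=O)OC(OC)c12 | intermediate (not isolated)
20 | benzyl 2-(ArB-oxy)-4-methoxy-3,6-dimethylbenzoate, racemic | O=C(OCc1ccccc1)c1c(C)cc(OC)c(C)c1Oc1c(OCc2ccccc2)c2COC(C)(C)Oc2c2C(=O)OC(OC)c12 | intermediate
21 | 2-(ArB-oxy)-4-methoxy-3,6-dimethylbenzoic acid with free B2–OH, racemic | O=C(O)c1c(C)cc(OC)c(C)c1Oc1c(O)c2COC(C)(C)Oc2c2C(=O)OC(OC)c12 | intermediate
22 | protected depsidone (B3/B4 acetonide, 3-methoxyphthalide), racemic | COc1cc(C)c2c(c1C)Oc1c(c3COC(C)(C)Oc3c3c1C(OC)OC3=O)OC2=O | intermediate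
23 | racemic lactol triol | COc1cc(C)c2c(c1C)Oc1c(c(CO)c(O)c3c1C(O)OC3=O)OC2=O | intermediate
24 | (R)-bis(propionate) of 23 (lactol O and B3–CH2O) | COc1cc(C)c2c(c1C)Oc1c(c(COC(=O)CC)c(O)c3c1[C@H](OC(=O)CC)OC3=O)OC2=O | intermediate
25 | CNP0321962.1, (R)-lactol | COc1cc(C)c2c(c1C)Oc1c(c(CO)c(O)c3c1[C@H](O)OC3=O)OC2=O | target

Total step count: 19. Longest linear sequence: 17 steps (steps 1–9, 11, 12, 14–19).

Steps most likely to fail

1. Step 14. The cycloaddition joins two fully substituted termini (both pyrone termini carry methyl groups and the alkyne carries a doubly ortho-substituted aryloxy group), so it may be too slow, and thermal decomposition or hydration of the ynol ether may overtake it. The fallback builds ring A on a small alkyne and forms the ether afterwards; it sets out from phenol 12 and pyrone 18. Benzyl propiolate is brominated (NBS, AgNO3 cat., acetone) to benzyl 3-bromoprop-2-ynoate F1. Heating F1 with 18 (toluene, 120 °C) gives, through the bicyclic bromolactone F2 and loss of carbon dioxide under the same polarisation control, benzyl 2-bromo-4-methoxy-3,6-dimethylbenzoate F3. Ullmann ether synthesis of F3 with 12 (CuCl, 2,2,6,6-tetramethylheptane-3,5-dione, Cs2CO3, NMP, 120 °C) then gives 20, where the route is rejoined.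

2. Step 19. Enzymatic transesterification at the crowded acylal may be slow, which would leave the liberated hemiacylal time to epimerise through ring opening to the formyl acid. The fallback replaces stereoselective synthesis by physical resolution and sets out from racemic 23. It is separated by preparative supercritical-fluid chromatography on an immobilised amylose carbamate phase (CO2 with acidified acetonitrile, sub-ambient temperature). The (R)-fraction is collected cold as 25; the (S)-fraction is re-equilibrated to the racemate in wet solvent and recycled.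

3. Step 12. The base or the chloride released may add to the very electrophilic ynoate, or the base may deprotonate the phthalide acetal carbon, instead of giving clean dehydrochlorination. The fallback avoids isolating the alkyne and sets out from chloroacrylate 15, which is used as an alkyne surrogate. Heating 15 with 18 (o-dichlorobenzene, 2,6-lutidine, 170 °C) should give the bicyclic chlorolactone F4, which loses carbon dioxide to the chlorocyclohexadiene F5. F5 aromatises by loss of hydrogen chloride to 20, where the route is rejoined.

Further compounds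
F1 | step 14 | benzyl 3-bromoprop-2-ynoate | O=C(OCc1ccccc1)C#CBr
F2 | step 14 | benzyl 5-bromo-8-methoxy-1,4-dimethyl-3-oxo-2-oxabicyclo[2.2.2]octa-5,7-diene-6-carboxylate | CC12C(=O)OC(C)(C=C1OC)C(C(=O)OCc1ccccc1)=C2Br
F3 | step 14 | benzyl 2-bromo-4-methoxy-3,6-dimethylbenzoate | O=C(OCc1ccccc1)c1c(C)cc(OC)c(C)c1Br
F0 | step 19 | none | none
F4 | step 12 | benzyl 5-(ArB-oxy)-5-chloro-8-methoxy-1,4-dimethyl-3-oxo-2-oxabicyclo[2.2.2]oct-7-ene-6-carboxylate | CC12C(=O)OC(C)(C=C1OC)C(C(=O)OCc1ccccc1)C2(Cl)Oc1c(OCc2ccccc2)c2COC(C)(C)Oc2c2C(=O)OC(OC)c12
F5 | step 12 | benzyl 6-(ArB-oxy)-6-chloro-4-methoxy-2,5-dimethylcyclohexa-2,4-diene-1-carboxylate | CC1=C(OC)C=C(C)C(C(=O)OCc2ccccc2)C1(Cl)Oc1c(OCc2ccccc2)c2COC(C)(C)Oc2c2C(=O)OC(OC)c12
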